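# Proposed total synthesis of monotesone A

## Analysis of the target

Monotesone A (20) is the 4'-O-prenyl ether of (2S)-eriodictyol. It is a chroman-4-one, with aromatic ring A fused to the oxygen heterocycle ring C, and it carries a catechol-derived ring B at C2. C2 is the only stereocentre, so no relative stereochemistry has to be managed. C2 is, however, benzylic, bonded to O1 and β to the C4 carbonyl, so its configuration is lost whenever base or strong acid opens ring C by E1cB cleavage of O1–C2 and closes it again. The aryl prenyl ether is the second weak point: it does not tolerate strong Brønsted or Lewis acid, hydrogenation, ozone or osmylation, and it rearranges on strong heating. Four phenolic oxygens must be told apart, and the alkylated one (O4') is not the most acidic one (O7), so direct prenylation of the parent tetraphenol is not an option. The difficulty therefore lies in the order of events more than in the skeleton. The strategy rests on the fact that O1 is both the carbinol oxygen of C2 and an aryl ether oxygen on C8a of ring A. If O1–C8a is the last bond of ring C to be made, C2 can be set beforehand as an ordinary secondary alcohol, and none of its four bonds is touched in the ring closure. This holds only while C4 is not a carbonyl, so C4 is carried as an exocyclic methylene.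

## Retrosynthetic reasoning

**20 ⇒ 19 (three O–Si bonds).** The last operation should do nothing except free phenols. O3', O5 and O7 of 20 are traced back to the tris(triisopropylsilyl) ether 19. Silicon is chosen because its removal needs no acid, strong base, hydrogen or oxidant, and each of those would damage the prenyl ether or C2. The forward step must stay near neutrality so that ring C does not open.

**19 ⇒ 17 + 18 (O4'–CH2 bond of the prenyl ether).** The prenyl alkene would not survive the unmasking of C4 or a hydrogenolysis, so it is attached after both. Cutting the ether gives phenol 17 and prenol 18. A Mitsunobu reaction joins them without external base, which protects C2. The bulky silyl group on O3' is meant to stay in place next to the transient phenoxide.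

**17 ⇒ 16 (O4'–benzyl bond).** O4' needs a placeholder that is orthogonal to silicon and inert to everything before this point. A benzyl ether serves, which gives 16. The forward hydrogenolysis must spare the benzylic O1–C2 bond and the aryl ketone.

**16 ⇒ 14 (C4=O from C4=CH2).** The carbonyl is the source of the lability at C2, so it is revealed only after ring C exists. Replacing the oxygen by CH2 gives the 4-methyleneflavan 14. The forward reaction is an oxidative cleavage of the only alkene in the molecule.

**14 ⇒ 13 (O1–C8a, key disconnection).** Cutting O1–C2 instead would return to an oxa-Michael closure, in which C2 is formed reversibly and without control. Cutting O1–C8a leaves C2 intact and leads to the bromo carbinol 13. With a methylene at C4, 13 has no aldol unit that carbonate base could cleave or dehydrate. The forward reaction is an intramolecular palladium-catalysed aryl etherification. In it, reductive elimination must be faster than β-hydride elimination.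

**13 ⇒ 8 + 11 (C2–C3).** The homoallylic alcohol motif of 13 is what an aldehyde allylation produces. Cutting C2–C3 gives the 2-arylallyl boronate 8 and the aldehyde 11. The union is convergent and sets C2 in a closed, catalyst-controlled transition state. It also tolerates the aryl bromide, which an allyl-lithium or allyl-magnesium reagent would not.

**8 ⇒ 7 ⇒ 6 ⇒ 5 ⇒ 4 (C–B, allylic C–O, C4=CH2).** The C–B bond comes from the carbonate 7 by copper catalysis, which leaves the C–Br bond alone. Carbonate 7 comes from the allylic alcohol 6, and 6 comes from the isopropenyl arene 5 by allylic oxidation with selenium. Halogen-based allylic functionalisation is avoided because it would attack the activated ring A. Arene 5 is the methylenation product of ketone 4.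

**4 ⇒ 3 ⇒ 2 ⇒ 1 (O–Si, O–CH3, C4–C4a).** Bromine sits meta to both ring A oxygens, a position that electrophilic bromination cannot reach, so it is bought in with 1. The methoxy groups of 1 direct acylation to the carbon next to bromine, which forms C4–C4a and gives 2. Methyl ethers cannot be removed at the end of the route, so they are exchanged early through 3 for the silyl ethers of 4.

**11 ⇒ 10 ⇒ 9 (O3'–Si, O4'–benzyl).** In 9 the hydroxyl para to the formyl group is the more acidic. One regioselective benzylation (giving 10) and one silylation (giving 11) therefore differentiate the catechol at the start.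

## Alternatives that were turned down

**Alternative 1:**
- *Disconnection and key step.* Ring A is opened at C4a–C5, so the final ring-forming event is an aromatisation. The precursor is the (2S)-2-aryl-2,3-dihydropyran-4-one A2, whose C8a bears a CH2-linked dioxinone. On heating, the dioxinone undergoes cycloreversion to the acylketene A3. The enol-ether carbon C4a then adds to the ketene carbon (the future C5), and tautomerisation gives the 3'-O-silyl ether A1 of the target.
- *For it.* Ring A appears with both phenols free and needs no protecting groups. The medium is neutral. The prenyl ether can be present from the start because no oxidant and no hydrogen are used, and only one desilylation follows. On protecting-group economy and on the number of steps after the key step it is clearly stronger than the chosen route.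
- *Against it.* C4a belongs to a push–pull vinylogous ester and is a weak carbon nucleophile. A3 has faster outlets: dimerisation, and O-acylation through the easily enolised C8 methylene. C-acylation of such a carbon by a ketene would be a new reaction. A2 needs an enantioselective pyranone synthesis followed by a delicate side-chain extension at C8a. Its C2 has the same β-aryloxy ketone lability as the target and would be exposed to temperatures near 110 °C.
- *Comparison.* The chosen strategy spends more steps. In return it closes its ring with a reaction of known behaviour, and it never heats or bases C2 while a carbonyl is conjugated to it.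

**Alternative 2:**
- *Disconnection and key step.* C3–C4 is cut and C2 is returned to an sp2 carbon, giving the 2-(1-arylvinyloxy)benzaldehyde A5. [Rh(cod)2]BF4 (monovalent rhodium) with a chiral bisphosphine inserts into the formyl C–H bond. Hydride is delivered to C2 and the acyl group to C3, which gives the tris-silyl ether A4.
- *For it.* One catalytic, fully atom-economical step closes ring C and sets C2. The prenyl ether is again carried throughout, and A4 is one desilylation away from the target. It is the shortest of all the plans and beats the chosen route on step count.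
- *Against it.* The six-membered ketone has to come from a seven-membered acyl rhodacycle, which competes with decarbonylation. It also competes with the regioisomeric insertion that places rhodium on the tertiary carbon and closes a five-membered ring. The formyl group is flanked by two ortho oxygens. Face-selective hydride delivery to an aryl- and aryloxy-substituted alkene carbon has no close model. The prenyl alkene is a competing ligand and a substrate for rhodium hydride isomerisation. A5 is an acid-labile enol ether that is awkward to make beside an aldehyde.
- *Comparison.* The chosen strategy separates the two tasks, setting the configuration by allylboration and closing the ring by etherification, and it assigns each task to an established reaction type.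

**Alternative 3:**
- *Disconnection and key step.* C3–C4 and O1–C2 are cut together, giving the salicylaldehyde A7 and the styrene A8. With trimethyl orthoformate A10 and a confined chiral Brønsted acid, A7 is converted into the 4-methoxy ortho-quinone methide A9. This adds to A8 to give the 2,4-cis-4-methoxyflavan A6.
- *For it.* It is the most convergent plan. Two bonds, ring C and C2 are formed in one step from two simple fragments, neither of which needs a halogen or boron. The fragments are easier to obtain than 8.
- *Against it.* A8 carries a para-alkoxy group, so the addition is likely to be stepwise through a planar benzylic cation at C2, the very carbon whose configuration matters. A8 is also prone to cationic oligomerisation. Both benzylic C–O bonds of A6 remain ionisable in the acidic medium, so C2 can erode after it has formed. The C4 stereocentre is made only to be destroyed, because the ether must still be hydrolysed and oxidised to the ketone. After that, the same debenzylation, prenylation and desilylation follow as in the chosen route, so the saving is limited to the front end.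
- *Comparison.* The chosen strategy creates C2 in a closed six-membered transition state without cationic character and then keeps it away from acid.

Key step: step 11

Assumption: the facial sense known for allyl pinacol boronate and benzaldehydes under TRIP catalysis ((S)-acid, Si-face attack, (S)-carbinol) is taken to hold for the 2-arylallyl boronate 8; should it be reversed, the equally available (R)-acid is used.

## Steps

**Step 1**
Reactants: 1 1-bromo-3,5-dimethoxybenzene
Product: 2 1-(2-bromo-4,6-dimethoxyphenyl)ethan-1-one
Conditions: AcCl (1.1 equiv), AlCl3 (1.2 equiv), CH2Cl2, 0 °C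
Reagents that add atoms: acetyl chloride, CC(=O)Cl
Why: Friedel–Crafts acylation; the carbon next to bromine is ortho to one methoxy group and para to the other, while the only other activated site lies crowded between both methoxy groups, so the acetyl group should enter beside bromine and create C4–C4a. Partial loss of the chelated ortho methyl group would be harmless because step 2 removes both.

**Step 2**
Reactants: 2 1-(2-bromo-4,6-dimethoxyphenyl)ethan-1-one
Product: 3 1-(2-bromo-4,6-dihydroxyphenyl)ethan-1-one
Conditions: BBr3 (4 equiv), CH2Cl2, −78 °C → rt; H2O
Reagents that add atoms: none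
Why: Lewis acid cleavage of aryl methyl ethers; BBr3 binds each ether oxygen (and the ketone, hence the excess) and bromide removes the methyl group by SN2. Aryl bromide and ketone are inert, and hydrolysis frees the resorcinol.

**Step 3**
Reactants: 3 1-(2-bromo-4,6-dihydroxyphenyl)ethan-1-one
Product: 4 1-[2-bromo-4,6-bis(triisopropylsilyloxy)phenyl]ethan-1-one
Conditions: TIPSOTf (2.5 equiv), 2,6-lutidine (3.5 equiv), CH2Cl2, 0 °C → rt
Reagents that add atoms: triisopropylsilyl triflate, CC(C)[Si](C(C)C)(C(C)C)OS(=O)(=O)C(F)(F)F
Why: O-silylation with a silyl triflate, which is reactive enough for the hydrogen-bonded ortho phenol, while the weak hindered base limits enol silylation. Triisopropylsilyl is preferred to smaller silyl groups because it must later withstand Cs2CO3 and a neighbouring alkoxide (step 11) yet still leaves with fluoride.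

**Step 4**
Reactants: 4 1-[2-bromo-4,6-bis(triisopropylsilyloxy)phenyl]ethan-1-one
Product: 5 1-bromo-2-(prop-1-en-2-yl)-3,5-bis(triisopropylsilyloxy)benzene
Conditions: Cp2TiMe2 (2.5 equiv), toluene, 70 °C, dark
Reagents that add atoms: dimethyltitanocene, [CH3-].[CH3-].[Ti+4].c1cc[cH-]c1.c1cc[cH-]c1
Why: Petasis methylenation; thermolysis of Cp2TiMe2 gives Cp2Ti=CH2, which adds to the carbonyl in a [2+2] sense and cycloreverts to the alkene. The reagent is not basic, so the hindered and easily enolised ketone is not deprotonated, and silyl transfer from the ortho oxygen to an enolate is avoided; aryl bromide and silyl ethers are inert.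

**Step 5**
Reactants: 5 1-bromo-2-(prop-1-en-2-yl)-3,5-bis(triisopropylsilyloxy)benzene
Product: 6 2-[2-bromo-4,6-bis(triisopropylsilyloxy)phenyl]prop-2-en-1-ol
Conditions: SeO2 (0.3 equiv), t-BuOOH (3 equiv, decane), CH2Cl2, 0 °C → rt
Reagents that add atoms: tert-butyl hydroperoxide, CC(C)(C)OO (oxygen relayed through SeO2, O=[Se]=O)
Why: Riley-type allylic oxidation; an ene reaction of SeO2 at the terminal CH2 and a [2,3]-sigmatropic shift of the allylseleninic acid place oxygen on the former methyl carbon. There is only one set of allylic hydrogens and the transposition regenerates the same skeleton, and unlike halogen electrophiles the reagent leaves the activated ring A alone.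

**Step 6**
Reactants: 6 2-[2-bromo-4,6-bis(triisopropylsilyloxy)phenyl]prop-2-en-1-ol
Product: 7 2-[2-bromo-4,6-bis(triisopropylsilyloxy)phenyl]prop-2-en-1-yl methyl carbonate
Conditions: ClCO2Me, pyridine, CH2Cl2, 0 °C
Reagents that add atoms: methyl chloroformate, COC(=O)Cl
Why: Acylation of an unhindered primary alcohol; the carbonate is chosen as leaving group because it releases its own alkoxide in step 7.

**Step 7**
Reactants: 7 2-[2-bromo-4,6-bis(triisopropylsilyloxy)phenyl]prop-2-en-1-yl methyl carbonate
Product: 8 2-{2-[2-bromo-4,6-bis(triisopropylsilyloxy)phenyl]prop-2-en-1-yl}-4,4,5,5-tetramethyl-1,3,2-dioxaborolane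
Conditions: B2pin2 (1.2 equiv), CuCl (5 mol %), KOt-Bu (5 mol %), Xantphos (5 mol %), THF, rt
Reagents that add atoms: bis(pinacolato)diboron, CC1(C)OB(OC1(C)C)B1OC(C)(C)C(C)(C)O1
Why: Copper-catalysed allylic borylation of a carbonate; a boryl complex of monovalent copper adds to the alkene with boron on the terminal carbon, the carbonate is expelled, and decarboxylation returns a copper alkoxide, so no stoichiometric base meets the aryl silyl ethers. The allyl unit is symmetric about its central carbon, so direct and transposed substitution give the same product, and the aryl bromide is untouched at room temperature.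

**Step 8**
Reactants: 9 3,4-dihydroxybenzaldehyde
Product: 10 4-benzyloxy-3-hydroxybenzaldehyde
Conditions: BnBr (1.0 equiv), NaHCO3 (1.5 equiv), MeCN, 80 °C
Reagents that add atoms: benzyl bromide, BrCc1ccccc1
Why: Williamson etherification; the hydroxyl para to the formyl group is the more acidic, so a weak base ionises it preferentially and one equivalent of halide should alkylate O4 selectively.

**Step 9**
Reactants: 10 4-benzyloxy-3-hydroxybenzaldehyde
Product: 11 4-benzyloxy-3-(triisopropylsilyloxy)benzaldehyde
Conditions: TIPSCl, imidazole, DMF, rt
Reagents that add atoms: triisopropylsilyl chloride, CC(C)[Si](Cl)(C(C)C)C(C)C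
Why: Standard phenol silylation; the bulky group is chosen because after step 13 it sits beside a free phenol, where a smaller silyl group could shuttle between the two catechol oxygens.

**Step 10**
Reactants: 8 2-{2-[2-bromo-4,6-bis(triisopropylsilyloxy)phenyl]prop-2-en-1-yl}-4,4,5,5-tetramethyl-1,3,2-dioxaborolane; 11 4-benzyloxy-3-(triisopropylsilyloxy)benzaldehyde
Product: 13 (S)-1-[4-benzyloxy-3-(triisopropylsilyloxy)phenyl]-3-[2-bromo-4,6-bis(triisopropylsilyloxy)phenyl]but-3-en-1-ol, via pinacol borate ester 12 (not isolated)
Conditions: (S)-TRIP (5 mol %), toluene, −30 °C; aq. NaHCO3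
Reagents that add atoms: none
Why: Chiral phosphoric acid-catalysed allylboration of an aromatic aldehyde through a closed six-membered chair; the acid hydrogen-bonds to the pseudoaxial boronate oxygen while its phosphoryl oxygen contacts the formyl hydrogen. The 2,4,6-triisopropylphenyl walls of the (S)-acid leave the Si face of 11 open, which sets (S)-C2 together with the C2–C3 bond. Work-up hydrolyses borate 12, and the aryl bromide and silyl ethers are spectators.

**Step 11**
Reactants: 13 (S)-1-[4-benzyloxy-3-(triisopropylsilyloxy)phenyl]-3-[2-bromo-4,6-bis(triisopropylsilyloxy)phenyl]but-3-en-1-ol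
Product: 14 (2S)-4'-benzyloxy-3',5,7-tris(triisopropylsilyloxy)-4-methyleneflavan
Conditions: Pd(OAc)2 (5 mol %), 2-(di-tert-butylphosphino)-1,1'-binaphthyl (6 mol %), Cs2CO3 (1.5 equiv), toluene, 70 °C
Reagents that add atoms: none
Why: Pd(OAc)2 (divalent palladium) is reduced in situ by the phosphine to a monoligated zerovalent palladium species that inserts into the C8a–Br bond of 13; Cs2CO3 takes the proton of the coordinated C2 hydroxyl, bromide leaves, and the resulting seven-membered oxapalladacycle (Pd, C8a, C4a, C4, C3, C2, O) collapses by C–O reductive elimination to 14. The closest known reaction type is the intramolecular palladium-catalysed etherification of aryl bromides with secondary alcohols under di-tert-butyl biaryl phosphines and carbonate base, which is established for chromans, so this is a known reaction on a new substrate. Ring C closes as a six-membered ring by reductive elimination; seen as a substitution at C8a the departing bromide lies outside the new ring (formally 6-exo), and no orbital-trajectory rule stands against it. No stereocentre is formed: O1–C8a is the only new bond, none of the four bonds at C2 is broken, and without a C4 carbonyl the C2–H and C3–H bonds are not acidic, so the (S) configuration from step 10 should be carried over with retention. The decisive selectivity is reductive elimination against β-hydride elimination of the benzylic C2–H from the palladium alkoxide; the bulky electron-rich ligand keeps palladium low-coordinate and crowded, which speeds reductive elimination, and both ring A oxygens are meta to C8a, so the aryl ligand is not made electron-rich by resonance, which helps the same step. The substrate adds further safeguards: the sp2 carbon C4 and the two ortho substituents on ring A hold the carbinol chain near the C–Br bond, a Heck insertion of the C4 methylene would need a three- or four-membered ring, and retro-allylation of the homoallylic alkoxide is shut off geometrically because the =CH2 terminus points away from palladium, towards O5, in the palladacycle. With C4 masked as a methylene there is no aldol unit, so carbonate can trigger neither retro-aldol cleavage nor dehydration, and the triisopropylsilyl ethers resist carbonate and transfer to the alkoxide far better than smaller silyl groups would.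

**Step 12**
Reactants: 14 (2S)-4'-benzyloxy-3',5,7-tris(triisopropylsilyloxy)-4-methyleneflavan
Product: 16 (2S)-4'-benzyloxy-3',5,7-tris(triisopropylsilyloxy)flavanone, via secondary ozonide 15 (not isolated)
Conditions: O3/O2, CH2Cl2, −78 °C (Sudan Red 7B end point); Me2S, −78 °C → rt
Reagents that add atoms: ozone, [O-][O+]=O
Why: Ozonolysis with reductive work-up; the 1,1-disubstituted alkene is the only alkene and reacts much faster than the arenes or the benzylic C–H bonds, and the dye marks the end point before they are attacked. The medium is neutral, so the newly labile C2 should keep its configuration.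

**Step 13**
Reactants: 16 (2S)-4'-benzyloxy-3',5,7-tris(triisopropylsilyloxy)flavanone
Product: 17 (2S)-4'-hydroxy-3',5,7-tris(triisopropylsilyloxy)flavanone
Conditions: H2 (1 atm), Pd/C (10 wt %), EtOAc, rt
Reagents that add atoms: none
Why: Hydrogenolysis of an aryl benzyl ether, routine on flavanones; the unhindered primary benzylic C–O bond is cleaved well before the secondary, ring-bound O1–C2 bond or the electron-rich aryl ketone if the reaction is stopped after one equivalent of hydrogen. A non-protic solvent keeps the silyl ethers intact.

**Step 14**
Reactants: 17 (2S)-4'-hydroxy-3',5,7-tris(triisopropylsilyloxy)flavanone; 18 prenol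
Product: 19 (2S)-4'-(3-methylbut-2-enyloxy)-3',5,7-tris(triisopropylsilyloxy)flavanone
Conditions: PPh3, DIAD, THF, 0 °C → rt
Reagents that add atoms: none
Why: Mitsunobu etherification; the only free phenol attacks the primary alkoxyphosphonium carbon of 18 by SN2, which should give the linear prenyl ether. No external base is present, so ring C should not open, and the phenoxide is short-lived and ion-paired, which together with the bulk of the silyl group disfavours a silyl shift from O3' to O4'.

**Step 15**
Reactants: 19 (2S)-4'-(3-methylbut-2-enyloxy)-3',5,7-tris(triisopropylsilyloxy)flavanone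
Product: 20 monotesone A, (2S)-5,7,3'-trihydroxy-4'-(3-methylbut-2-enyloxy)flavanone
Conditions: Bu4NF/AcOH (1:1, 3.5 equiv), THF, 0 °C
Reagents that add atoms: none
Why: Fluoride-induced cleavage of aryl silyl ethers, fast even for triisopropylsilyl because phenoxide is a good leaving group. Acetic acid protonates each phenoxide as it forms, so the basicity needed for E1cB opening of ring C and racemisation at C2 is never reached, and the prenyl ether is inert.

## Compound list

1 | 1-bromo-3,5-dimethoxybenzene | COc1cc(Br)cc(OC)c1 | starting material
2 | 1-(2-bromo-4,6-dimethoxyphenyl)ethan-1-one | CC(=O)c1c(Br)cc(OC)cc1OC | intermediate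
3 | 1-(2-bromo-4,6-dihydroxyphenyl)ethan-1-one | CC(=O)c1c(Br)cc(O)cc1O | intermediate
4 | 1-[2-bromo-4,6-bis(triisopropylsilyloxy)phenyl]ethan-1-one | CC(=O)c1c(Br)cc(O[Si](C(C)C)(C(C)C)C(C)C)cc1O[Si](C(C)C)(C(C)C)C(C)C | intermediate
5 | 1-bromo-2-(prop-1-en-2-yl)-3,5-bis(triisopropylsilyloxy)benzene | CC(=C)c1c(Br)cc(O[Si](C(C)C)(C(C)C)C(C)C)cc1O[Si](C(C)C)(C(C)C)C(C)C | intermediate
6 | 2-[2-bromo-4,6-bis(triisopropylsilyloxy)phenyl]prop-2-en-1-ol | OCC(=C)c1c(Br)cc(O[Si](C(C)C)(C(C)C)C(C)C)cc1O[Si](C(C)C)(C(C)C)C(C)C | intermediate
7 | 2-[2-bromo-4,6-bis(triisopropylsilyloxy)phenyl]prop-2-en-1-yl methyl carbonate | COC(=O)OCC(=C)c1c(Br)cc(O[Si](C(C)C)(C(C)C)C(C)C)cc1O[Si](C(C)C)(C(C)C)C(C)C | intermediate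
8 | 2-{2-[2-bromo-4,6-bis(triisopropylsilyloxy)phenyl]prop-2-en-1-yl}-4,4,5,5-tetramethyl-1,3,2-dioxaborolane | CC1(C)OB(CC(=C)c2c(Br)cc(O[Si](C(C)C)(C(C)C)C(C)C)cc2O[Si](C(C)C)(C(C)C)C(C)C)OC1(C)C | intermediate
9 | 3,4-dihydroxybenzaldehyde | O=Cc1ccc(O)c(O)c1 | starting material
10 | 4-benzyloxy-3-hydroxybenzaldehyde | O=Cc1ccc(OCc2ccccc2)c(O)c1 | intermediate
11 | 4-benzyloxy-3-(triisopropylsilyloxy)benzaldehyde | O=Cc1ccc(OCc2ccccc2)c(O[Si](C(C)C)(C(C)C)C(C)C)c1 | intermediate
12 | pinacol borate ester of 13 ((S), O–B(pin) at C2; not isolated) | c1ccccc1COc1ccc([C@@H](OB2OC(C)(C)C(C)(C)O2)CC(=C)c2c(Br)cc(O[Si](C(C)C)(C(C)C)C(C)C)cc2O[Si](C(C)C)(C(C)C)C(C)C)cc1O[Si](C(C)C)(C(C)C)C(C)C | intermediate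
13 | (S)-1-[4-benzyloxy-3-(triisopropylsilyloxy)phenyl]-3-[2-bromo-4,6-bis(triisopropylsilyloxy)phenyl]but-3-en-1-ol | c1ccccc1COc1ccc([C@@H](O)CC(=C)c2c(Br)cc(O[Si](C(C)C)(C(C)C)C(C)C)cc2O[Si](C(C)C)(C(C)C)C(C)C)cc1O[Si](C(C)C)(C(C)C)C(C)C | intermediate
14 | (2S)-4'-benzyloxy-3',5,7-tris(triisopropylsilyloxy)-4-methyleneflavan | c1ccccc1COc1ccc([C@@H]2CC(=C)c3c(O[Si](C(C)C)(C(C)C)C(C)C)cc(O[Si](C(C)C)(C(C)C)C(C)C)cc3O2)cc1O[Si](C(C)C)(C(C)C)C(C)C | intermediate
15 | secondary ozonide of 14 (spiro-1,2,4-trioxolane at C4, either C4 epimer, 2S; not isolated) | c1ccccc1COc1ccc([C@@H]2CC3(OCOO3)c4c(O[Si](C(C)C)(C(C)C)C(C)C)cc(O[Si](C(C)C)(C(C)C)C(C)C)cc4O2)cc1O[Si](C(C)C)(C(C)C)C(C)C | intermediate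
16 | (2S)-4'-benzyloxy-3',5,7-tris(triisopropylsilyloxy)flavanone | c1ccccc1COc1ccc([C@@H]2CC(=O)c3c(O[Si](C(C)C)(C(C)C)C(C)C)cc(O[Si](C(C)C)(C(C)C)C(C)C)cc3O2)cc1O[Si](C(C)C)(C(C)C)C(C)C | intermediate
17 | (2S)-4'-hydroxy-3',5,7-tris(triisopropylsilyloxy)flavanone | Oc1ccc([C@@H]2CC(=O)c3c(O[Si](C(C)C)(C(C)C)C(C)C)cc(O[Si](C(C)C)(C(C)C)C(C)C)cc3O2)cc1O[Si](C(C)C)(C(C)C)C(C)C | intermediate
18 | prenol (3-methylbut-2-en-1-ol) | CC(C)=CCO | starting material
19 | (2S)-4'-(3-methylbut-2-enyloxy)-3',5,7-tris(triisopropylsilyloxy)flavanone | CC(C)=CCOc1ccc([C@@H]2CC(=O)c3c(O[Si](C(C)C)(C(C)C)C(C)C)cc(O[Si](C(C)C)(C(C)C)C(C)C)cc3O2)cc1O[Si](C(C)C)(C(C)C)C(C)C | intermediate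
20 | monotesone A, (2S)-5,7,3'-trihydroxy-4'-(3-methylbut-2-enyloxy)flavanone | CC(C)=CCOc1ccc([C@@H]2CC(=O)c3c(O)cc(O)cc3O2)cc1O | target

## Step count and least certain steps

Total: 15 steps. The longest linear sequence is 13 steps (steps 1–7 from 1 to 8, then steps 10–15). The ring B branch (steps 8 and 9) joins at step 10.

**Step 11 (key step).**
- *What may go wrong.* The most likely failure is β-hydride elimination from the palladium alkoxide, because the C2–H bond is benzylic and electron-rich. This would oxidise C2 and remove the bromine reductively. The palladium hydride released could then move the exocyclic double bond into the ring or into conjugation. Slow turnover would also give carbonate more time to attack the silyl ethers.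
- *Fallback.* The polarity of the ring closure is reversed, so that ring A supplies the oxygen nucleophile and C2 becomes the electrophile. It sets out from 8 and 11. Step 10 is repeated with (R)-TRIP and gives, through the (R)-configured pinacol borate ester F1, the (R)-carbinol F2. Miyaura borylation of its C–Br bond (PdCl2(dppf), B2pin2, KOAc, dioxane, 80 °C) would give the aryl pinacol boronate F3, and NaBO3·4H2O in THF/H2O would convert this into the phenol F4. An intramolecular Mitsunobu reaction (PPh3, DIAD, toluene, 0 °C) then closes O1–C2 with inversion and rejoins the route at 14. Its own weakness is partial ionisation of the electron-rich benzylic carbinol.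

**Step 10.**
- *What may go wrong.* The twisted, doubly ortho-substituted aryl group on the central allyl carbon lies close to the pseudoaxial boronate oxygen, where the acid binds. This may slow the catalysed pathway and lower the facial selectivity. The bulky meta silyloxy group of 11 may also fit the catalyst pocket poorly.
- *Fallback.* A catalytic asymmetric Nozaki–Hiyama–Kishi allylation replaces the allylboration. This reaction type is established for 2-substituted allyl halides and aromatic aldehydes. It sets out from 6, which is converted with MsCl/Et3N and then LiCl (THF) into the 2-arylallyl chloride F5. CrCl2 (divalent chromium, 10 mol %), a tridentate bis(oxazolinyl)carbazole ligand, Mn powder and Me3SiCl in THF would couple F5 with 11, without touching the aryl bromide, to give the trimethylsilyl ether F6. Citric acid in MeOH cleaves this selectively and rejoins the route at 13.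

**Step 5.**
- *What may go wrong.* The alkene is shielded by the perpendicular ring A, so the ene step may be slow. Longer exposure invites over-oxidation of the allylic alcohol, and selenium residues can be hard to remove. A borohydride treatment of the crude mixture would return over-oxidised material.
- *Fallback.* The allylic oxidation is replaced by epoxidation and isomerisation. It sets out from 5. Buffered m-CPBA (NaHCO3, CH2Cl2, 0 °C) would give the racemic 2-aryl-2-methyloxirane F7. Diethylaluminium 2,2,6,6-tetramethylpiperidide, Et2Al(NC9H18), in toluene at 0 °C would open this by syn-elimination towards the methyl group and rejoin the route at 6.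

**Step 12.**
- *What may go wrong.* Ozone may also attack the two electron-rich arenes or the benzylic C–H bonds of the benzyl ether and of C2 if the end point is passed.
- *Fallback.* The cleavage is done in two stages without ozone. It sets out from 14. OsO4 (cat.) with N-methylmorpholine N-oxide in acetone/H2O would give the 4-hydroxy-4-(hydroxymethyl)flavan F8, whose C4 configuration is irrelevant. NaIO4 in THF/H2O at neutral pH cleaves F8 and rejoins the route at 16.

**Step 14.**
- *What may go wrong.* The silyl group may migrate from O3' to the neighbouring phenoxide before alkylation, which would place the prenyl group on the wrong oxygen. The ortho-hindered phenol may react sluggishly. Some transposed (SN2') substitution is also possible.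
- *Fallback.* Activation of the alcohol is exchanged for direct alkylation with a halide under halophilic assistance. It sets out from 17, which is treated with prenyl bromide and Ag2O in toluene at rt. No soluble base is present and the phenol is alkylated as it is metalated. The route is rejoined at 19 without any new compound (F0).

## Further compounds

F1 | step 11 | (R)-configured pinacol borate ester, enantiomer of 12 | c1ccccc1COc1ccc([C@H](OB2OC(C)(C)C(C)(C)O2)CC(=C)c2c(Br)cc(O[Si](C(C)C)(C(C)C)C(C)C)cc2O[Si](C(C)C)(C(C)C)C(C)C)cc1O[Si](C(C)C)(C(C)C)C(C)C
F2 | step 11 | (R)-1-[4-benzyloxy-3-(triisopropylsilyloxy)phenyl]-3-[2-bromo-4,6-bis(triisopropylsilyloxy)phenyl]but-3-en-1-ol | c1ccccc1COc1ccc([C@H](O)CC(=C)c2c(Br)cc(O[Si](C(C)C)(C(C)C)C(C)C)cc2O[Si](C(C)C)(C(C)C)C(C)C)cc1O[Si](C(C)C)(C(C)C)C(C)C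
F3 | step 11 | (R)-1-[4-benzyloxy-3-(triisopropylsilyloxy)phenyl]-3-[2-(4,4,5,5-tetramethyl-1,3,2-dioxaborolan-2-yl)-4,6-bis(triisopropylsilyloxy)phenyl]but-3-en-1-ol | c1ccccc1COc1ccc([C@H](O)CC(=C)c2c(B3OC(C)(C)C(C)(C)O3)cc(O[Si](C(C)C)(C(C)C)C(C)C)cc2O[Si](C(C)C)(C(C)C)C(C)C)cc1O[Si](C(C)C)(C(C)C)C(C)C
F4 | step 11 | (R)-1-[4-benzyloxy-3-(triisopropylsilyloxy)phenyl]-3-[2-hydroxy-4,6-bis(triisopropylsilyloxy)phenyl]but-3-en-1-ol | c1ccccc1COc1ccc([C@H](O)CC(=C)c2c(O)cc(O[Si](C(C)C)(C(C)C)C(C)C)cc2O[Si](C(C)C)(C(C)C)C(C)C)cc1O[Si](C(C)C)(C(C)C)C(C)C
F5 | step 10 | 1-bromo-2-(3-chloroprop-1-en-2-yl)-3,5-bis(triisopropylsilyloxy)benzene | ClCC(=C)c1c(Br)cc(O[Si](C(C)C)(C(C)C)C(C)C)cc1O[Si](C(C)C)(C(C)C)C(C)C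
F6 | step 10 | trimethylsilyl ether of 13 ((S)) | c1ccccc1COc1ccc([C@@H](O[Si](C)(C)C)CC(=C)c2c(Br)cc(O[Si](C(C)C)(C(C)C)C(C)C)cc2O[Si](C(C)C)(C(C)C)C(C)C)cc1O[Si](C(C)C)(C(C)C)C(C)C
F7 | step 5 | 2-[2-bromo-4,6-bis(triisopropylsilyloxy)phenyl]-2-methyloxirane (racemic) | CC1(CO1)c1c(Br)cc(O[Si](C(C)C)(C(C)C)C(C)C)cc1O[Si](C(C)C)(C(C)C)C(C)C
F8 | step 12 | (2S)-4'-benzyloxy-4-hydroxy-4-(hydroxymethyl)-3',5,7-tris(triisopropylsilyloxy)flavan (either C4 epimer) | c1ccccc1COc1ccc([C@@H]2CC(O)(CO)c3c(O[Si](C(C)C)(C(C)C)C(C)C)cc(O[Si](C(C)C)(C(C)C)C(C)C)cc3O2)cc1O[Si](C(C)C)(C(C)C)C(C)C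
F0 | step 14 | none | none
A1 | alternative 1 | (2S)-3'-O-(tert-butyldimethylsilyl)monotesone A | CC(C)=CCOc1ccc([C@@H]2CC(=O)c3c(O)cc(O)cc3O2)cc1O[Si](C)(C)C(C)(C)C
A2 | alternative 1 | (2S)-2-[3-(tert-butyldimethylsilyloxy)-4-(3-methylbut-2-enyloxy)phenyl]-6-[(2,2-dimethyl-4-oxo-4H-1,3-dioxin-6-yl)methyl]-2,3-dihydro-4H-pyran-4-one | CC(C)=CCOc1ccc([C@@H]2CC(=O)C=C(CC3=CC(=O)OC(C)(C)O3)O2)cc1O[Si](C)(C)C(C)(C)C
A3 | alternative 1 | acylketene, 4-{(2S)-2-[3-(tert-butyldimethylsilyloxy)-4-(3-methylbut-2-enyloxy)phenyl]-4-oxo-2,3-dihydro-4H-pyran-6-yl}-3-oxobut-1-en-1-one | CC(C)=CCOc1ccc([C@@H]2CC(=O)C=C(CC(=O)C=C=O)O2)cc1O[Si](C)(C)C(C)(C)C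
A4 | alternative 2 | (2S)-3',5,7-tris-O-(tert-butyldimethylsilyl)monotesone A | CC(C)=CCOc1ccc([C@@H]2CC(=O)c3c(O[Si](C)(C)C(C)(C)C)cc(O[Si](C)(C)C(C)(C)C)cc3O2)cc1O[Si](C)(C)C(C)(C)C
A5 | alternative 2 | 2-{1-[3-(tert-butyldimethylsilyloxy)-4-(3-methylbut-2-enyloxy)phenyl]vinyloxy}-4,6-bis(tert-butyldimethylsilyloxy)benzaldehyde | CC(C)=CCOc1ccc(C(=C)Oc2cc(O[Si](C)(C)C(C)(C)C)cc(O[Si](C)(C)C(C)(C)C)c2C=O)cc1O[Si](C)(C)C(C)(C)C
A6 | alternative 3 | (2S,4S)-2,4-cis-4'-benzyloxy-4-methoxy-3',5,7-tris(tert-butyldimethylsilyloxy)flavan | c1ccccc1COc1ccc([C@@H]2C[C@H](OC)c3c(O[Si](C)(C)C(C)(C)C)cc(O[Si](C)(C)C(C)(C)C)cc3O2)cc1O[Si](C)(C)C(C)(C)C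
A7 | alternative 3 | 2-hydroxy-4,6-bis(tert-butyldimethylsilyloxy)benzaldehyde | O=Cc1c(O)cc(O[Si](C)(C)C(C)(C)C)cc1O[Si](C)(C)C(C)(C)C
A8 | alternative 3 | 4-benzyloxy-3-(tert-butyldimethylsilyloxy)styrene | C=Cc1ccc(OCc2ccccc2)c(O[Si](C)(C)C(C)(C)C)c1
A9 | alternative 3 | 6-(methoxymethylidene)-3,5-bis(tert-butyldimethylsilyloxy)cyclohexa-2,4-dien-1-one (4-methoxy ortho-quinone methide) | COC=C1C(=O)C=C(O[Si](C)(C)C(C)(C)C)C=C1O[Si](C)(C)C(C)(C)C
A10 | alternative 3 | trimethyl orthoformate | COC(OC)OC
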